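**Retrosynthetic overview**
- Target ⇐ C15‑O‑PMB ether ⇐ C8 acylation / C14 allylic oxidation / desilylation ⇐ α‑methylenation (Mannich, then elimination) of a cis‑fused γ‑lactone macrocycle.
- Ten‑membered carbocycle ⇐ ring‑closing metathesis at C1=C10 of a seco‑diene lactone; ring order: γ‑lactone (O6–C12) first, carbocycle second. Both ring olefins are cis within the ring (E by CIP).
- C8–C9 ⇐ Felkin/1,3‑anti Hosomi–Sakurai addition of a 2‑(silyloxymethyl)allylsilane to a C8 aldehyde; C7–C11 ⇐ Fráter–Seebach anti‑alkylation with tert‑butyl bromoacetate.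
- C6 carbinol (first stereocentre) ⇐ ketoreductase reduction of an achiral γ,δ‑unsaturated β‑keto ester; C4=C5 ⇐ E‑selective Wittig reaction of an α‑PMB‑oxy ketone.

Assumption: atom labels C1–C15 follow germacranolide numbering of the target (C6 lactone oxygen, C8 ester, C14 aldehyde carbon, C15 hydroxymethyl carbon); metal salts that are only the pre‑work‑up form of a numbered compound are not numbered separately.

Abbreviations: PMB = 4‑methoxybenzyl, TES = triethylsilyl, TBS = tert‑butyldimethylsilyl, TBDPS = tert‑butyldiphenylsilyl, CDI = 1,1'‑carbonyldiimidazole.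

**Step 1**
Reactants: 1 2‑chloro‑N‑methoxy‑N‑methylacetamide; 2 4‑methoxybenzyl alcohol
Product: 4 N‑methoxy‑2‑[(4‑methoxybenzyl)oxy]‑N‑methylacetamide, via sodium 4‑methoxybenzyl oxide 3 (not isolated)
Conditions: NaH, THF, 0 °C; then 1, 0 °C → rt
Reagents that add atoms: none
Why: Williamson ether synthesis, in which the alkoxide displaces the activated α‑chloride (SN2) and leaves the Weinreb amide untouched.

**Step 2**
Reactants: 4 N‑methoxy‑2‑[(4‑methoxybenzyl)oxy]‑N‑methylacetamide; 5 but‑3‑en‑1‑ylmagnesium bromide (CH2=CHCH2CH2MgBr)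
Product: 6 1‑[(4‑methoxybenzyl)oxy]hex‑5‑en‑2‑one
Conditions: THF, 0 °C; sat. aq. NH4Cl
Reagents that add atoms: none
Why: Weinreb ketone synthesis, in which the chelated tetrahedral magnesium adduct prevents over‑addition and gives the ketone on work‑up.

**Step 3**
Reactants: 6 1‑[(4‑methoxybenzyl)oxy]hex‑5‑en‑2‑one; 7 ethyl (triphenylphosphoranylidene)acetate
Product: 8 ethyl (2E)‑3‑{[(4‑methoxybenzyl)oxy]methyl}hepta‑2,6‑dienoate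
Conditions: toluene, 110 °C, 24 h; minor Z isomer removed by chromatography
Reagents that add atoms: none
Why: Wittig olefination with a stabilised ylide, which with α‑alkoxy ketones places the ester trans to the CH2OPMB group and so fixes the C4=C5 geometry (C3 cis to C6) of the target.

**Step 4**
Reactants: 8 ethyl (2E)‑3‑{[(4‑methoxybenzyl)oxy]methyl}hepta‑2,6‑dienoate
Product: 9 (2E)‑3‑{[(4‑methoxybenzyl)oxy]methyl}hepta‑2,6‑dienoic acid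
Conditions: LiOH·H2O, THF/MeOH/H2O, rt; then 1 M HCl to pH 3 at 0 °C
Reagents that add atoms: lithium hydroxide, [Li+].[OH-]
Why: ester saponification, which does not disturb the β,β‑disubstituted olefin geometry or the PMB ether.

**Step 5**
Reactants: 9 (2E)‑3‑{[(4‑methoxybenzyl)oxy]methyl}hepta‑2,6‑dienoic acid; 10 potassium ethyl malonate
Product: 13 ethyl (4E)‑5‑{[(4‑methoxybenzyl)oxy]methyl}‑3‑oxonona‑4,8‑dienoate, via acyl imidazolide 11 (not isolated), via acylmalonic acid monoester 12 (not isolated)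
Conditions: CDI, THF, rt; then 10, MgCl2, Et3N, MeCN, rt → 40 °C; 1 M HCl work‑up
Reagents that add atoms: none
Why: Masamune–Brooks homologation, in which the magnesium malonate half‑ester is C‑acylated by the acyl imidazolide and decarboxylates to the β‑keto ester.

**Step 6**
Reactants: 13 ethyl (4E)‑5‑{[(4‑methoxybenzyl)oxy]methyl}‑3‑oxonona‑4,8‑dienoate
Product: 14 ethyl (3S,4E)‑3‑hydroxy‑5‑(PMB‑oxymethyl)nona‑4,8‑dienoate
Conditions: ketoreductase (NADPH‑dependent alcohol dehydrogenase, (S)‑selective enzyme chosen from a commercial panel), NADP+ (cat.), iPrOH (15% v/v), KH2PO4/K2HPO4 buffer pH 7.0, DMSO (5% v/v), 30 °C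
Reagents that add atoms: none
Why: enzymatic asymmetric carbonyl reduction, in which the ketoreductase delivers hydride from NADPH (recycled by isopropanol) to one face of the prochiral ketone only, chemoselectively 1,2, and thereby sets C6 as the first stereocentre in high ee.

**Step 7**
Reactants: 14 ethyl (3S,4E)‑3‑hydroxy‑5‑(PMB‑oxymethyl)nona‑4,8‑dienoate; 15 tert‑butyl bromoacetate
Product: 17 4‑tert‑butyl 1‑ethyl (2R)‑2‑[(1R,2E)‑1‑hydroxy‑3‑(PMB‑oxymethyl)hepta‑2,6‑dien‑1‑yl]butanedioate, via dilithium dianion 16 (not isolated)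
Conditions: LiN(iPr)2 (2.2 equiv), THF, −78 → −20 °C; then 15, DMPU, −78 → −40 °C; sat. aq. NH4Cl at −40 °C
Reagents that add atoms: none
Why: Fráter–Seebach alkylation, in which the chelated alkoxide–enolate dianion is alkylated on the face opposite the C6 substituent and so sets C7 anti to O6.

**Step 8**
Reactants: 17 4‑tert‑butyl 1‑ethyl (2R)‑2‑[(1R,2E)‑1‑hydroxy‑3‑(PMB‑oxymethyl)hepta‑2,6‑dien‑1‑yl]butanedioate
Product: 18 4‑tert‑butyl 1‑ethyl (2R)‑2‑[(1R,2E)‑3‑(PMB‑oxymethyl)‑1‑(TES‑oxy)hepta‑2,6‑dien‑1‑yl]butanedioate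
Conditions: Et3SiCl, imidazole, DMF, 0 °C
Reagents that add atoms: triethylsilyl chloride, CC[Si](Cl)(CC)CC
Why: silyl ether formation, which masks O6 so that it cannot lactonise and installs the β‑silyloxy group that later directs 1,3‑anti induction.

**Step 9**
Reactants: 18 4‑tert‑butyl 1‑ethyl (2R)‑2‑[(1R,2E)‑3‑(PMB‑oxymethyl)‑1‑(TES‑oxy)hepta‑2,6‑dien‑1‑yl]butanedioate
Product: 19 tert‑butyl (3R,4R,5E)‑3‑formyl‑6‑(PMB‑oxymethyl)‑4‑(TES‑oxy)deca‑5,9‑dienoate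
Conditions: iBu2AlH (1.15 equiv), CH2Cl2, −78 °C; MeOH quench, aq. KNaC4H4O6; aldehyde used at once
Reagents that add atoms: none
Why: partial ester reduction, in which the ethyl ester is reduced through a stable tetrahedral aluminium adduct at −78 °C while the tert‑butyl ester is inert, and C7 is not epimerised at this temperature.

**Step 10**
Reactants: 20 2‑[(trimethylsilyl)methyl]allyl acetate
Product: 21 2‑[(trimethylsilyl)methyl]prop‑2‑en‑1‑ol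
Conditions: K2CO3 (cat.), MeOH, rt
Reagents that add atoms: none
Why: base‑catalysed transesterification (methanolysis) of the acetate, which the allylsilane tolerates.

**Step 11**
Reactants: 21 2‑[(trimethylsilyl)methyl]prop‑2‑en‑1‑ol
Product: 22 tert‑butyl(diphenyl)({2‑[(trimethylsilyl)methyl]prop‑2‑en‑1‑yl}oxy)silane
Conditions: tBuPh2SiCl, imidazole, CH2Cl2, rt
Reagents that add atoms: tert‑butyldiphenylsilyl chloride, CC(C)(C)[Si](Cl)(c1ccccc1)c1ccccc1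
Why: silylation of the primary alcohol gives the robust C14–O protecting group on the C9–C10–C14 allylsilane.

**Step 12**
Reactants: 19 tert‑butyl (3R,4R,5E)‑3‑formyl‑6‑(PMB‑oxymethyl)‑4‑(TES‑oxy)deca‑5,9‑dienoate; 22 tert‑butyl(diphenyl)({2‑[(trimethylsilyl)methyl]prop‑2‑en‑1‑yl}oxy)silane
Product: 23 tert‑butyl (3S,4R,5E)‑3‑[(1R)‑1‑hydroxy‑3‑(TBDPS‑oxymethyl)but‑3‑en‑1‑yl]‑6‑(PMB‑oxymethyl)‑4‑(TES‑oxy)deca‑5,9‑dienoate
Conditions: BF3·OEt2 (1.5 equiv), 22 (2 equiv), CH2Cl2, −78 °C; sat. aq. NaHCO3 quench at −78 °C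
Reagents that add atoms: none
Why: Hosomi–Sakurai allylation under a non‑chelating Lewis acid, in which Felkin–Anh attack anti to the C6 branch and 1,3‑anti induction from the β‑silyloxy group reinforce each other for this 2,3‑anti aldehyde and set C8 syn to the C7 side chain and anti to O6.

**Step 13**
Reactants: 23 tert‑butyl (3S,4R,5E)‑3‑[(1R)‑1‑hydroxy‑3‑(TBDPS‑oxymethyl)but‑3‑en‑1‑yl]‑6‑(PMB‑oxymethyl)‑4‑(TES‑oxy)deca‑5,9‑dienoate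
Product: 24 tert‑butyl (3S,4R,5E)‑3‑[(1R)‑1‑(TBS‑oxy)‑3‑(TBDPS‑oxymethyl)but‑3‑en‑1‑yl]‑6‑(PMB‑oxymethyl)‑4‑(TES‑oxy)deca‑5,9‑dienoate
Conditions: TBSOTf, 2,6‑lutidine, CH2Cl2, −78 °C
Reagents that add atoms: tert‑butyldimethylsilyl triflate, CC(C)(C)[Si](C)(C)OS(=O)(=O)C(F)(F)F
Why: fast silylation of O8 prevents the wrong (O8–C12) lactone and leaves O6 as the only oxygen that is unmasked later.

**Step 14**
Reactants: 24 tert‑butyl (3S,4R,5E)‑3‑[(1R)‑1‑(TBS‑oxy)‑3‑(TBDPS‑oxymethyl)but‑3‑en‑1‑yl]‑6‑(PMB‑oxymethyl)‑4‑(TES‑oxy)deca‑5,9‑dienoate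
Product: 26 (4R,5R)‑4‑[(1R)‑1‑(TBS‑oxy)‑3‑(TBDPS‑oxymethyl)but‑3‑en‑1‑yl]‑5‑[(1E)‑2‑(PMB‑oxymethyl)hexa‑1,5‑dien‑1‑yl]dihydrofuran‑2(3H)‑one, via hydroxy ester 25 (not isolated)
Conditions: PPTS, MeOH/CH2Cl2, 0 °C → rt; then solvent switch, TsOH·H2O (10 mol %), toluene, 45 °C
Reagents that add atoms: none
Why: selective solvolysis of the most labile silyl ether (TES) followed by acid‑catalysed 5‑exo lactonisation of the γ‑hydroxy tert‑butyl ester gives the cis‑4,5‑disubstituted γ‑lactone with no stereocentre touched.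

**Step 15**
Reactants: 26 (4R,5R)‑4‑[(1R)‑1‑(TBS‑oxy)‑3‑(TBDPS‑oxymethyl)but‑3‑en‑1‑yl]‑5‑[(1E)‑2‑(PMB‑oxymethyl)hexa‑1,5‑dien‑1‑yl]dihydrofuran‑2(3H)‑one
Product: 27 (3aR,4R,6E,10E,11aR)‑4‑(TBS‑oxy)‑6‑(TBDPS‑oxymethyl)‑10‑(PMB‑oxymethyl)‑3a,4,5,8,9,11a‑hexahydrocyclodeca[b]furan‑2(3H)‑one
Conditions: second‑generation Hoveyda–Grubbs catalyst RuCl2(H2IMes)(=CH‑C6H4‑2‑OiPr) (15 mol %), 1,4‑benzoquinone (20 mol %), toluene (1 mM), 90 °C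
Reagents that add atoms: none
Why: ring‑closing metathesis between the terminal C1 olefin and the 1,1‑disubstituted C10 olefin, driven by loss of ethene and pre‑organised by the cis C4=C5 bond and the cis‑fused lactone, gives the ring‑cis trisubstituted C1=C10 olefin favoured in a ten‑membered ring.

**Step 16**
Reactants: 27 (3aR,4R,6E,10E,11aR)‑4‑(TBS‑oxy)‑6‑(TBDPS‑oxymethyl)‑10‑(PMB‑oxymethyl)‑3a,4,5,8,9,11a‑hexahydrocyclodeca[b]furan‑2(3H)‑one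
Product: 29 (3aR,4R,6E,10E,11aR)‑3‑[(dimethylamino)methyl]‑4‑(TBS‑oxy)‑6‑(TBDPS‑oxymethyl)‑10‑(PMB‑oxymethyl)‑3a,4,5,8,9,11a‑hexahydrocyclodeca[b]furan‑2(3H)‑one (C3 epimers), via lithium enolate 28 (not isolated)
Conditions: LiN(iPr)2, THF, −78 °C; then Eschenmoser's salt, −78 °C → rt
Reagents that add atoms: Eschenmoser's salt (N,N‑dimethylmethyleneiminium iodide), C=[N+](C)C.[I-]
Why: Mannich reaction of the lactone enolate (the only acidic site) with the iminium salt introduces C13, and the new C11 centre is irrelevant because it becomes sp2 in the next step.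

**Step 17**
Reactants: 29 (3aR,4R,6E,10E,11aR)‑3‑[(dimethylamino)methyl]‑4‑(TBS‑oxy)‑6‑(TBDPS‑oxymethyl)‑10‑(PMB‑oxymethyl)‑3a,4,5,8,9,11a‑hexahydrocyclodeca[b]furan‑2(3H)‑one
Product: 31 (3aR,4R,6E,10E,11aR)‑3‑methylidene‑4‑(TBS‑oxy)‑6‑(TBDPS‑oxymethyl)‑10‑(PMB‑oxymethyl)‑3a,4,5,8,9,11a‑hexahydrocyclodeca[b]furan‑2(3H)‑one, via trimethylammonium iodide 30 (not isolated)
Conditions: MeI (excess), CH2Cl2/MeOH, rt; then sat. aq. NaHCO3, EtOAc, rt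
Reagents that add atoms: none
Why: N‑quaternisation followed by E1cB (Hofmann‑type) elimination of trimethylamine gives the α‑methylene‑γ‑butyrolactone under mild base.

**Step 18**
Reactants: 31 (3aR,4R,6E,10E,11aR)‑3‑methylidene‑4‑(TBS‑oxy)‑6‑(TBDPS‑oxymethyl)‑10‑(PMB‑oxymethyl)‑3a,4,5,8,9,11a‑hexahydrocyclodeca[b]furan‑2(3H)‑one
Product: 32 (3aS,4R,6E,10E,11aR)‑4‑hydroxy‑6‑(hydroxymethyl)‑10‑(PMB‑oxymethyl)‑3‑methylidene‑3a,4,5,8,9,11a‑hexahydrocyclodeca[b]furan‑2(3H)‑one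
Conditions: HF·pyridine (excess), pyridine, THF, 0 °C → rt, 36 h
Reagents that add atoms: none
Why: fluoride‑mediated global desilylation under buffered, non‑basic conditions that the α‑methylene lactone and the PMB ether tolerate.

**Step 19**
Reactants: 32 (3aS,4R,6E,10E,11aR)‑4‑hydroxy‑6‑(hydroxymethyl)‑10‑(PMB‑oxymethyl)‑3‑methylidene‑3a,4,5,8,9,11a‑hexahydrocyclodeca[b]furan‑2(3H)‑one
Product: 33 (3aS,4R,6E,10E,11aR)‑4‑hydroxy‑10‑(PMB‑oxymethyl)‑3‑methylidene‑2‑oxo‑2,3,3a,4,5,8,9,11a‑octahydrocyclodeca[b]furan‑6‑carbaldehyde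
Conditions: MnO2 (activated, 20 equiv), CH2Cl2, rt
Reagents that add atoms: none
Why: chemoselective allylic oxidation, in which MnO2 oxidises only the primary allylic C14 alcohol and leaves the non‑allylic C8 carbinol and the olefin geometry unchanged.

**Step 20**
Reactants: 33 (3aS,4R,6E,10E,11aR)‑4‑hydroxy‑10‑(PMB‑oxymethyl)‑3‑methylidene‑2‑oxo‑2,3,3a,4,5,8,9,11a‑octahydrocyclodeca[b]furan‑6‑carbaldehyde; 34 3‑methylbutanoic anhydride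
Product: 35 [(3aS,4R,6E,10E,11aR)‑6‑formyl‑10‑(PMB‑oxymethyl)‑3‑methylidene‑2‑oxo‑2,3,3a,4,5,8,9,11a‑octahydrocyclodeca[b]furan‑4‑yl] 3‑methylbutanoate
Conditions: 34, DMAP, Et3N, CH2Cl2, 0 °C → rt
Reagents that add atoms: none
Why: DMAP‑catalysed acylation of the only free hydroxyl (C8) with retention of configuration.

**Step 21**
Reactants: 35 [(3aS,4R,6E,10E,11aR)‑6‑formyl‑10‑(PMB‑oxymethyl)‑3‑methylidene‑2‑oxo‑2,3,3a,4,5,8,9,11a‑octahydrocyclodeca[b]furan‑4‑yl] 3‑methylbutanoate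
Product: 36 [(3aS,4R,6E,10E,11aR)‑6‑formyl‑10‑(hydroxymethyl)‑3‑methylidene‑2‑oxo‑2,3,3a,4,5,8,9,11a‑octahydrocyclodeca[b]furan‑4‑yl] 3‑methylbutanoate (target)
Conditions: DDQ (1.3 equiv), CH2Cl2/aq. KH2PO4–K2HPO4 buffer pH 7 (10:1), 0 °C
Reagents that add atoms: none
Why: oxidative cleavage of the PMB ether by DDQ (benzylic hydride abstraction, then hydrolysis of the oxocarbenium ion) frees the C15 alcohol under neutral conditions that the enal, the ester and the α‑methylene lactone tolerate.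

**Compound list**
1 | 2‑chloro‑N‑methoxy‑N‑methylacetamide | CON(C)C(=O)CCl | starting material
2 | 4‑methoxybenzyl alcohol | COc1ccc(CO)cc1 | starting material
3 | sodium 4‑methoxybenzyl oxide | [Na+].[O-]Cc1ccc(OC)cc1 | intermediate
4 | N‑methoxy‑2‑[(4‑methoxybenzyl)oxy]‑N‑methylacetamide | CON(C)C(=O)COCc1ccc(OC)cc1 | intermediate
5 | but‑3‑en‑1‑ylmagnesium bromide | C=CCC[Mg]Br | starting material
6 | 1‑[(4‑methoxybenzyl)oxy]hex‑5‑en‑2‑one | C=CCCC(=O)COCc1ccc(OC)cc1 | intermediate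
7 | ethyl (triphenylphosphoranylidene)acetate | CCOC(=O)C=P(c1ccccc1)(c1ccccc1)c1ccccc1 | starting material
8 | ethyl (2E)‑3‑{[(4‑methoxybenzyl)oxy]methyl}hepta‑2,6‑dienoate | CCOC(=O)/C=C(/COCc1ccc(OC)cc1)CCC=C | intermediate
9 | (2E)‑3‑{[(4‑methoxybenzyl)oxy]methyl}hepta‑2,6‑dienoic acid | OC(=O)/C=C(/COCc1ccc(OC)cc1)CCC=C | intermediate
10 | potassium ethyl malonate | CCOC(=O)CC(=O)[O-].[K+] | starting material
11 | (2E)‑1‑(imidazol‑1‑yl)‑3‑(PMB‑oxymethyl)hepta‑2,6‑dien‑1‑one (acyl imidazolide) | O=C(/C=C(/COCc1ccc(OC)cc1)CCC=C)n1ccnc1 | intermediate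
12 | (4E)‑2‑(ethoxycarbonyl)‑5‑(PMB‑oxymethyl)‑3‑oxonona‑4,8‑dienoic acid (acylmalonic acid monoester) | CCOC(=O)C(C(=O)O)C(=O)/C=C(/COCc1ccc(OC)cc1)CCC=C | intermediate
13 | ethyl (4E)‑5‑{[(4‑methoxybenzyl)oxy]methyl}‑3‑oxonona‑4,8‑dienoate | CCOC(=O)CC(=O)/C=C(/COCc1ccc(OC)cc1)CCC=C | intermediate
14 | ethyl (3S,4E)‑3‑hydroxy‑5‑(PMB‑oxymethyl)nona‑4,8‑dienoate | CCOC(=O)C[C@H](O)/C=C(/COCc1ccc(OC)cc1)CCC=C | intermediate
15 | tert‑butyl bromoacetate | CC(C)(C)OC(=O)CBr | starting material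
16 | dilithium dianion (alkoxide/ester enolate) of 14 | [Li+].[Li+].CCOC([O-])=C[C@H]([O-])/C=C(/COCc1ccc(OC)cc1)CCC=C | intermediate
17 | 4‑tert‑butyl 1‑ethyl (2R)‑2‑[(1R,2E)‑1‑hydroxy‑3‑(PMB‑oxymethyl)hepta‑2,6‑dien‑1‑yl]butanedioate | CCOC(=O)[C@H](CC(=O)OC(C)(C)C)[C@H](O)/C=C(/COCc1ccc(OC)cc1)CCC=C | intermediate
18 | 4‑tert‑butyl 1‑ethyl (2R)‑2‑[(1R,2E)‑3‑(PMB‑oxymethyl)‑1‑(TES‑oxy)hepta‑2,6‑dien‑1‑yl]butanedioate | CCOC(=O)[C@H](CC(=O)OC(C)(C)C)[C@H](O[Si](CC)(CC)CC)/C=C(/COCc1ccc(OC)cc1)CCC=C | intermediate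
19 | tert‑butyl (3R,4R,5E)‑3‑formyl‑6‑(PMB‑oxymethyl)‑4‑(TES‑oxy)deca‑5,9‑dienoate | O=C[C@H](CC(=O)OC(C)(C)C)[C@H](O[Si](CC)(CC)CC)/C=C(/COCc1ccc(OC)cc1)CCC=C | intermediate
20 | 2‑[(trimethylsilyl)methyl]allyl acetate | CC(=O)OCC(=C)C[Si](C)(C)C | starting material
21 | 2‑[(trimethylsilyl)methyl]prop‑2‑en‑1‑ol | OCC(=C)C[Si](C)(C)C | intermediate
22 | tert‑butyl(diphenyl)({2‑[(trimethylsilyl)methyl]prop‑2‑en‑1‑yl}oxy)silane | C=C(CO[Si](c1ccccc1)(c1ccccc1)C(C)(C)C)C[Si](C)(C)C | intermediate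
23 | tert‑butyl (3S,4R,5E)‑3‑[(1R)‑1‑hydroxy‑3‑(TBDPS‑oxymethyl)but‑3‑en‑1‑yl]‑6‑(PMB‑oxymethyl)‑4‑(TES‑oxy)deca‑5,9‑dienoate | C=C(CO[Si](c1ccccc1)(c1ccccc1)C(C)(C)C)C[C@@H](O)[C@H](CC(=O)OC(C)(C)C)[C@H](O[Si](CC)(CC)CC)/C=C(/COCc1ccc(OC)cc1)CCC=C | intermediate
24 | tert‑butyl (3S,4R,5E)‑3‑[(1R)‑1‑(TBS‑oxy)‑3‑(TBDPS‑oxymethyl)but‑3‑en‑1‑yl]‑6‑(PMB‑oxymethyl)‑4‑(TES‑oxy)deca‑5,9‑dienoate | C=C(CO[Si](c1ccccc1)(c1ccccc1)C(C)(C)C)C[C@@H](O[Si](C)(C)C(C)(C)C)[C@H](CC(=O)OC(C)(C)C)[C@H](O[Si](CC)(CC)CC)/C=C(/COCc1ccc(OC)cc1)CCC=C | intermediate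
25 | tert‑butyl (3R,4R,5E)‑3‑[(1R)‑1‑(TBS‑oxy)‑3‑(TBDPS‑oxymethyl)but‑3‑en‑1‑yl]‑4‑hydroxy‑6‑(PMB‑oxymethyl)deca‑5,9‑dienoate | C=C(CO[Si](c1ccccc1)(c1ccccc1)C(C)(C)C)C[C@@H](O[Si](C)(C)C(C)(C)C)[C@H](CC(=O)OC(C)(C)C)[C@H](O)/C=C(/COCc1ccc(OC)cc1)CCC=C | intermediate
26 | (4R,5R)‑4‑[(1R)‑1‑(TBS‑oxy)‑3‑(TBDPS‑oxymethyl)but‑3‑en‑1‑yl]‑5‑[(1E)‑2‑(PMB‑oxymethyl)hexa‑1,5‑dien‑1‑yl]dihydrofuran‑2(3H)‑one | O=C1O[C@H](/C=C(/COCc2ccc(OC)cc2)CCC=C)[C@H]([C@H](O[Si](C)(C)C(C)(C)C)CC(=C)CO[Si](c2ccccc2)(c2ccccc2)C(C)(C)C)C1 | intermediate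
27 | (3aR,4R,6E,10E,11aR)‑4‑(TBS‑oxy)‑6‑(TBDPS‑oxymethyl)‑10‑(PMB‑oxymethyl)‑3a,4,5,8,9,11a‑hexahydrocyclodeca[b]furan‑2(3H)‑one | O=C1O[C@@H]2/C=C(/COCc3ccc(OC)cc3)CC/C=C(/CO[Si](c3ccccc3)(c3ccccc3)C(C)(C)C)C[C@@H](O[Si](C)(C)C(C)(C)C)[C@@H]2C1 | intermediate
28 | lithium enolate of 27 | [Li+].[O-]C1O[C@@H]2/C=C(/COCc3ccc(OC)cc3)CC/C=C(/CO[Si](c3ccccc3)(c3ccccc3)C(C)(C)C)C[C@@H](O[Si](C)(C)C(C)(C)C)[C@@H]2C=1 | intermediate
29 | (3aR,4R,6E,10E,11aR)‑3‑[(dimethylamino)methyl]‑4‑(TBS‑oxy)‑6‑(TBDPS‑oxymethyl)‑10‑(PMB‑oxymethyl)‑3a,4,5,8,9,11a‑hexahydrocyclodeca[b]furan‑2(3H)‑one (C3 epimers) | CN(C)CC1C(=O)O[C@@H]2/C=C(/COCc3ccc(OC)cc3)CC/C=C(/CO[Si](c3ccccc3)(c3ccccc3)C(C)(C)C)C[C@@H](O[Si](C)(C)C(C)(C)C)[C@H]12 | intermediate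
30 | trimethylammonium iodide of 29 | [I-].C[N+](C)(C)CC1C(=O)O[C@@H]2/C=C(/COCc3ccc(OC)cc3)CC/C=C(/CO[Si](c3ccccc3)(c3ccccc3)C(C)(C)C)C[C@@H](O[Si](C)(C)C(C)(C)C)[C@H]12 | intermediate
31 | (3aR,4R,6E,10E,11aR)‑3‑methylidene‑4‑(TBS‑oxy)‑6‑(TBDPS‑oxymethyl)‑10‑(PMB‑oxymethyl)‑3a,4,5,8,9,11a‑hexahydrocyclodeca[b]furan‑2(3H)‑one | C=C1C(=O)O[C@@H]2/C=C(/COCc3ccc(OC)cc3)CC/C=C(/CO[Si](c3ccccc3)(c3ccccc3)C(C)(C)C)C[C@@H](O[Si](C)(C)C(C)(C)C)[C@H]12 | intermediate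
32 | (3aS,4R,6E,10E,11aR)‑4‑hydroxy‑6‑(hydroxymethyl)‑10‑(PMB‑oxymethyl)‑3‑methylidene‑3a,4,5,8,9,11a‑hexahydrocyclodeca[b]furan‑2(3H)‑one | C=C1C(=O)O[C@@H]2/C=C(/COCc3ccc(OC)cc3)CC/C=C(/CO)C[C@@H](O)[C@H]12 | intermediate
33 | (3aS,4R,6E,10E,11aR)‑4‑hydroxy‑10‑(PMB‑oxymethyl)‑3‑methylidene‑2‑oxo‑2,3,3a,4,5,8,9,11a‑octahydrocyclodeca[b]furan‑6‑carbaldehyde | C=C1C(=O)O[C@@H]2/C=C(/COCc3ccc(OC)cc3)CC/C=C(/C=O)C[C@@H](O)[C@H]12 | intermediate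
34 | 3‑methylbutanoic anhydride | CC(C)CC(=O)OC(=O)CC(C)C | starting material
35 | [(3aS,4R,6E,10E,11aR)‑6‑formyl‑10‑(PMB‑oxymethyl)‑3‑methylidene‑2‑oxo‑2,3,3a,4,5,8,9,11a‑octahydrocyclodeca[b]furan‑4‑yl] 3‑methylbutanoate | C=C1C(=O)O[C@@H]2/C=C(/COCc3ccc(OC)cc3)CC/C=C(/C=O)C[C@@H](OC(=O)CC(C)C)[C@H]12 | intermediate
36 | [(3aS,4R,6E,10E,11aR)‑6‑formyl‑10‑(hydroxymethyl)‑3‑methylidene‑2‑oxo‑2,3,3a,4,5,8,9,11a‑octahydrocyclodeca[b]furan‑4‑yl] 3‑methylbutanoate | C=C1C(=O)O[C@@H]2/C=C(/CO)CC/C=C(/C=O)C[C@@H](OC(=O)CC(C)C)[C@H]12 | target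

**Totals and risks**
Total step count: 21. Longest linear sequence: 19 steps (steps 1–9, then 12–21; steps 10–11 make allylsilane 22).

The three steps most likely to fail:

Step 15 (ring‑closing metathesis). Closing a ten‑membered ring onto a hindered 1,1‑disubstituted olefin can give dimers or the ring‑trans olefin. The fallback sets out from 24 and inverts the order of ring formation. The same C1=C10 metathesis is run on the open‑chain triene, whose C6–C7–C8 segment is not yet locked in the lactone, to give the macrocyclic ester tert‑butyl 2‑[(1S,2R,4E,8E,10R)‑2‑(TBS‑oxy)‑4‑(TBDPS‑oxymethyl)‑8‑(PMB‑oxymethyl)‑10‑(TES‑oxy)cyclodeca‑4,8‑dien‑1‑yl]acetate F6. PPTS in MeOH then frees O6 to give the hydroxy ester tert‑butyl 2‑[(1R,2R,4E,8E,10R)‑10‑hydroxy‑2‑(TBS‑oxy)‑4‑(TBDPS‑oxymethyl)‑8‑(PMB‑oxymethyl)cyclodeca‑4,8‑dien‑1‑yl]acetate F7, which lactonises with catalytic TsOH and comes back to the route at 27.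

Step 7 (Fráter–Seebach alkylation with an α‑bromo ester). Proton transfer to the dianion or premature lactonisation of the product alkoxide onto the tert‑butyl ester can erode the yield. The fallback sets out from 13. C‑Alkylation with 15 (K2CO3, acetone, rt) gives the racemic, configurationally labile keto diester 4‑tert‑butyl 1‑ethyl 2‑[(2E)‑3‑(PMB‑oxymethyl)hepta‑2,6‑dienoyl]butanedioate F1. A ketoreductase screened for the anti product then reduces it under dynamic kinetic resolution (pH 7–8, where C7 epimerises fast), setting C6 and C7 together, and comes back to the route at 17.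

Step 12 (Hosomi–Sakurai allylation). The allylsilane may react slowly, and BF3 may erode the TES ether or trigger lactonisation of the new γ‑hydroxy tert‑butyl ester. The fallback sets out from 19 and uses a more nucleophilic enol silane under the same Felkin/1,3‑anti model. Commercial hydroxyacetone is silylated (tBuPh2SiCl, imidazole) to 1‑(TBDPS‑oxy)propan‑2‑one F2, which is converted (LiN(iPr)2, Me3SiCl, THF, −78 °C) into tert‑butyl(diphenyl)({2‑[(trimethylsilyl)oxy]prop‑2‑en‑1‑yl}oxy)silane F3. A Mukaiyama aldol of F3 with 19 (BF3·OEt2, CH2Cl2, −78 °C) gives tert‑butyl (3S,4R,5E)‑3‑[(1R)‑1‑hydroxy‑3‑oxo‑4‑(TBDPS‑oxy)butyl]‑6‑(PMB‑oxymethyl)‑4‑(TES‑oxy)deca‑5,9‑dienoate F4. TBSOTf/2,6‑lutidine gives tert‑butyl (3S,4R,5E)‑3‑[(1R)‑1‑(TBS‑oxy)‑3‑oxo‑4‑(TBDPS‑oxy)butyl]‑6‑(PMB‑oxymethyl)‑4‑(TES‑oxy)deca‑5,9‑dienoate F5. Non‑basic Petasis methylenation of the C10 ketone (Cp2TiMe2, toluene, 70 °C) comes back to the route at 24.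

**Further compounds**
F1 | step 7 | 4‑tert‑butyl 1‑ethyl 2‑[(2E)‑3‑(PMB‑oxymethyl)hepta‑2,6‑dienoyl]butanedioate (racemic) | CCOC(=O)C(CC(=O)OC(C)(C)C)C(=O)/C=C(/COCc1ccc(OC)cc1)CCC=C
F2 | step 12 | 1‑(TBDPS‑oxy)propan‑2‑one | CC(=O)CO[Si](c1ccccc1)(c1ccccc1)C(C)(C)C
F3 | step 12 | tert‑butyl(diphenyl)({2‑[(trimethylsilyl)oxy]prop‑2‑en‑1‑yl}oxy)silane | C=C(O[Si](C)(C)C)CO[Si](c1ccccc1)(c1ccccc1)C(C)(C)C
F4 | step 12 | tert‑butyl (3S,4R,5E)‑3‑[(1R)‑1‑hydroxy‑3‑oxo‑4‑(TBDPS‑oxy)butyl]‑6‑(PMB‑oxymethyl)‑4‑(TES‑oxy)deca‑5,9‑dienoate | O=C(CO[Si](c1ccccc1)(c1ccccc1)C(C)(C)C)C[C@@H](O)[C@H](CC(=O)OC(C)(C)C)[C@H](O[Si](CC)(CC)CC)/C=C(/COCc1ccc(OC)cc1)CCC=C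
F5 | step 12 | tert‑butyl (3S,4R,5E)‑3‑[(1R)‑1‑(TBS‑oxy)‑3‑oxo‑4‑(TBDPS‑oxy)butyl]‑6‑(PMB‑oxymethyl)‑4‑(TES‑oxy)deca‑5,9‑dienoate | O=C(CO[Si](c1ccccc1)(c1ccccc1)C(C)(C)C)C[C@@H](O[Si](C)(C)C(C)(C)C)[C@H](CC(=O)OC(C)(C)C)[C@H](O[Si](CC)(CC)CC)/C=C(/COCc1ccc(OC)cc1)CCC=C
F6 | step 15 | tert‑butyl 2‑[(1S,2R,4E,8E,10R)‑2‑(TBS‑oxy)‑4‑(TBDPS‑oxymethyl)‑8‑(PMB‑oxymethyl)‑10‑(TES‑oxy)cyclodeca‑4,8‑dien‑1‑yl]acetate | CC[Si](CC)(CC)O[C@@H]1/C=C(/COCc2ccc(OC)cc2)CC/C=C(/CO[Si](c2ccccc2)(c2ccccc2)C(C)(C)C)C[C@@H](O[Si](C)(C)C(C)(C)C)[C@@H]1CC(=O)OC(C)(C)C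
F7 | step 15 | tert‑butyl 2‑[(1R,2R,4E,8E,10R)‑10‑hydroxy‑2‑(TBS‑oxy)‑4‑(TBDPS‑oxymethyl)‑8‑(PMB‑oxymethyl)cyclodeca‑4,8‑dien‑1‑yl]acetate | O[C@@H]1/C=C(/COCc2ccc(OC)cc2)CC/C=C(/CO[Si](c2ccccc2)(c2ccccc2)C(C)(C)C)C[C@@H](O[Si](C)(C)C(C)(C)C)[C@@H]1CC(=O)OC(C)(C)C
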